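Late in the run I expect a flask at rest, so I reckon that end state first, as a fraction of the charge of D.

    D.E ⇌ X (K1 = 2.8, k1 = 0.088 s⁻¹)
    D + E → D.E (k2 = 0.29 M⁻¹ s⁻¹)
    L ⇌ D.E, rate k3*(cs3 - [D.E]) while solid is left; crystals form when [D.E] > cs3 (cs3 = 7.5 mM, k3 = 0.14 s⁻¹)
    D → G (k4 = 0.057 s⁻¹)
    Q ⇌ E, rate k5*(csat - [E]) (k5 = 1.2 s⁻¹, csat = 200 mM)

D 0.57 M; Q 200 mM (held); time 3.0 h

- why nothing more happens at 3.0 h, or that something still does (all of D has reacted / forward and back rates have come level / it is still moving)
- share of the D used up at 3.0 h
- D.E at 3.0 h, in percent of the D charged
- G at 3.0 h, in percent of the D charged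

- what is said of D.E includes L
- L is a solid; its amount is given per volume of the solution
- at the start none of E is dissolved
- the reaction counts as stopped when no species that holds the D changes by six tenths of a point or more over the second half of the time
- run time (flask): 3.0 h

1. The half-life of D by its decay to G alone is 0.20 min, far shorter than the 3.0 h of the run, so D does not outlast the run.

2. While crystals stand, dissolved D.E holds 1.32 % of the charge and X holds 2.8 times that, so X takes 3.68 %. I call this the X share: solubility times equilibrium constant, over the charge of D.

3. Bound from above: E stays below saturation, so the selectivity towards D.E reaches at most 50.4 %. Taking off the X share leaves D.E at 46.8 %.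

4. Bound from below, as an estimate: with D held at its full charge, supply and use balance with E at 87.9 % of saturation, which gives a selectivity of 47.2 %. I also reckon the rise of E as a start of 0.732 s with no E, and in that start I put 4.17 % of D to G. That leaves D.E at 41.6 %.

5. The forecast says all of D has reacted, conversion 100 %, D.E 43.2 % (from 42.2 % to 45.2 %) and G 53.2 % (from 51.2 % to 54.2 %), on the ground that “crystals persist, so dissolved D.E stays” at solubility. Its D.E lies above my lower bound and below my upper one.

The simulation gives all of D has reacted, conversion 100 %, D.E 43.1 % and G 53.2 %. This flask already reads D.E 43.1 % at 0.300 h, and 43.1 % at 30.0 h. X stands at 3.68 %, level with the X share. With 0.14 M of D in the neighbouring flask, the X share grows to 15.0 %. Its G of 52.2 % then leaves D.E 32.8 %. The neighbouring flask holds X 15.0 % and D.E 32.8 %, of which L is 27.5 %.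

(Its constants are assumed; no experiment stands behind them.)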